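A direct plan would grow ring A from open-chain pieces on the oxygen of 2,4-dibromophenol A1: O-alkylation with methyl bromoacetate A2, crossed Claisen extension to tert-butyl 4-(2,4-dibromophenoxy)-3-oxobutanoate A3, Michael addition to acrolein A4, and an acid-induced decarboxylation–aldol condensation to 2-(2,4-dibromophenoxy)cyclohex-2-en-1-one A5.
Oxidative aromatization of A5 would then give 2-(2,4-dibromophenoxy)phenol A6, dibromination would give 2,4-dibromo-6-(2,4-dibromophenoxy)phenol A7, and O-methylation of A7 would give the target.
Weak point one, the five-step run-up from A1 through A2, A3, A4 and A5 to A6: alkylation, Claisen, Michael, aldol and dehydrogenation would deliver only an unsubstituted benzene ring, so most of the route would build no feature of the target.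
Weak point two, the acid cascade that follows the union of A3 with A4 and leads to A5: a free aliphatic aldehyde would have to survive hot acid while ring closure depends on enolization toward the aryloxy-bearing CH2, with aldehyde self-condensation and loss of the aryloxide as competing paths.
Weak point three, the late dibromination of A6 to A7: the pattern of ring A would rest on a contest of directing groups (OH against the aryloxy oxygen, ring A against ring B) on the finished diphenyl ether, where under- or over-brominated congeners are very hard to remove.

**Retrosynthetic overview**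
Numbering: ring A is the anisole ring (C1 OMe, C2 Br, C4 Br, C6 O-aryl); ring B is the 2,4-dibromophenoxy ring (C1' O, C2' Br, C4' Br). The target is achiral.
Both rings are 2,4-dibromophenol units, and the target is the O-methyl ether of their O1'-to-C6 dimer, the linkage expected from the presumed oxidative coupling of that phenol in its biogenesis. The key disconnection is therefore the bridging O–C6 bond of ring A.
The coupling is staged as a formal dehydrogenative cross-dimerization with polarity reversal: C6–H of one monomer is iodinated, the phenol is methylated, the iodide is raised to a trivalent aryl(2,4,6-trimethoxyphenyl)iodonium salt, and the phenoxide of the second monomer displaces iodine at C6 by metal-free ligand coupling.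
No ring is formed at any stage: both rings, all four bromines and the full substitution pattern come in with the monomer, so the long ring construction and the late bromination disappear, and the methyl ether is in place before the rings are joined.

Key step: step 4

**Step 1**
Reactants: 1 2,4-dibromophenol
Product: 2 2,4-dibromo-6-iodophenol
Conditions: NIS (1.05 equiv), TsOH·H2O (10 mol%), MeCN, rt, dark
Reagents that add atoms: N-iodosuccinimide, O=C1CCC(=O)N1I
Why: Electrophilic aromatic iodination of a phenol by acid-activated NIS should occur only at C6, the single position ortho or para to OH that is not blocked by bromine, and the mild iodine source should leave the C–Br bonds in place.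

**Step 2**
Reactants: 2 2,4-dibromo-6-iodophenol
Product: 3 1,5-dibromo-3-iodo-2-methoxybenzene
Conditions: MeI (1.5 equiv), K2CO3 (2 equiv), DMF, rt
Reagents that add atoms: iodomethane, CI
Why: Williamson O-methylation of the acidic 2,6-dihalophenoxide with unhindered iodomethane should be clean, and it sets the methyl ether before the coupling so that ring A can later act only as the electrophile.

**Step 3**
Reactants: 3 1,5-dibromo-3-iodo-2-methoxybenzene; 4 1,3,5-trimethoxybenzene
Product: 6 (3,5-dibromo-2-methoxyphenyl)(2,4,6-trimethoxyphenyl)iodonium 4-methylbenzenesulfonate, via [hydroxy(tosyloxy)iodo]arene 5 (not isolated)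
Conditions: mCPBA (1.05 equiv), TsOH·H2O (1.05 equiv), MeCN, 77 °C, 1 h; then 4 (1.05 equiv), 77 °C → rt; trituration with Et2O
Reagents that add atoms: p-toluenesulfonic acid, Cc1ccc(cc1)S(O)(=O)=O
Why: One-pot oxidation of the aryl iodide by mCPBA/TsOH to the [hydroxy(tosyloxy)iodo]arene 5, followed by electrophilic aromatic substitution on the very electron-rich 1,3,5-trimethoxybenzene, is the standard synthesis of aryl(2,4,6-trimethoxyphenyl)iodonium tosylates, tolerates ortho substituents and electron-poor aryl iodides, and should leave the aryl bromides and the methyl ether untouched.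

**Step 4**
Reactants: 1 2,4-dibromophenol; 6 (3,5-dibromo-2-methoxyphenyl)(2,4,6-trimethoxyphenyl)iodonium 4-methylbenzenesulfonate
Product: 9 1,5-dibromo-3-(2,4-dibromophenoxy)-2-methoxybenzene, via potassium 2,4-dibromophenoxide 7 (not isolated), via aryloxy-λ3-iodane 8 (not isolated)
Conditions: 1 (1.2 equiv), t-BuOK (1.1 equiv), THF, 0 °C, 15 min; then 6 (1.0 equiv), rt → 40 °C
Reagents that add atoms: none
Why: Metal-free O-arylation of a phenoxide with an unsymmetrical diaryliodonium salt: phenoxide 7 displaces tosylate at trivalent iodine to give the T-shaped aryloxy-λ3-iodane 8, which collapses by ligand coupling (a three-centre reductive elimination at iodine) to the diaryl ether and an aryl iodide. The closest known reaction type is the mild arylation of phenols with aryl(2,4,6-trimethoxyphenyl)iodonium salts and, in this compound class, the coupling of bromophenoxides with brominated diphenyliodonium salts to polybrominated diphenyl ethers. No ring is closed and no stereocentre is formed; the step joins O1' of ring B to C6 of ring A, the bond of the presumed oxidative dimerization of 2,4-dibromophenol. The selectivity needed is transfer of the 3,5-dibromo-2-methoxyphenyl group and not the trimethoxyphenyl group; this is secured because the electron-rich trimethoxyphenyl ligand is a poor acceptor for ipso attack, while the transferred aryl is ortho-substituted and electron-poor (two meta bromines, and a flanked OMe twisted out of conjugation). Strictly ipso substitution, without an aryne although H5 of ring A lies between the iodonium centre and a bromine, is secured by having no base stronger than the weakly basic phenoxide in the flask (phenol in excess over t-BuOK). The four C–Br bonds should be inert because no transition metal and no radical initiator is present.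

**Compound list**
1 | 2,4-dibromophenol | Oc1ccc(Br)cc1Br | starting material
2 | 2,4-dibromo-6-iodophenol | Oc1c(Br)cc(Br)cc1I | intermediate
3 | 1,5-dibromo-3-iodo-2-methoxybenzene | COc1c(Br)cc(Br)cc1I | intermediate
4 | 1,3,5-trimethoxybenzene | COc1cc(OC)cc(OC)c1 | starting material
5 | 1,5-dibromo-3-[hydroxy(tosyloxy)-λ3-iodanyl]-2-methoxybenzene (the [hydroxy(tosyloxy)iodo]arene of 3, formed in situ) | COc1c(Br)cc(Br)cc1I(O)OS(=O)(=O)c1ccc(C)cc1 | intermediate
6 | (3,5-dibromo-2-methoxyphenyl)(2,4,6-trimethoxyphenyl)iodonium 4-methylbenzenesulfonate | COc1cc(OC)c([I+]c2cc(Br)cc(Br)c2OC)c(OC)c1.Cc1ccc(cc1)S([O-])(=O)=O | intermediate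
7 | potassium 2,4-dibromophenoxide (formed in situ) | [K+].[O-]c1ccc(Br)cc1Br | intermediate
8 | (2,4-dibromophenoxy)(3,5-dibromo-2-methoxyphenyl)(2,4,6-trimethoxyphenyl)-λ3-iodane (formed in situ) | COc1cc(OC)c(I(Oc2ccc(Br)cc2Br)c2cc(Br)cc(Br)c2OC)c(OC)c1 | intermediate
9 | 1,5-dibromo-3-(2,4-dibromophenoxy)-2-methoxybenzene (achiral) | COc1c(Br)cc(Br)cc1Oc1ccc(Br)cc1Br | target

**Total step count:** 4
**Longest linear sequence:** 4 steps (1 → 2 → 3 → 6 → 9)

**Steps most likely to fail**

Step 4 (key step). What may go wrong: deprotonation of H5 of the iodonium aryl group with aryne formation and cine substitution, competing transfer of the trimethoxyphenyl group, or slow ligand coupling of the hindered, weakly nucleophilic phenoxide. The fallback exchanges the polarity of the two rings, so that the other aryl–oxygen bond (O–C1' of ring B) is formed. It sets out from iodide 3, which would undergo iodine–magnesium exchange (i-PrMgCl·LiCl, THF, −40 °C; C–I reacts far faster than C–Br), quench with B(OMe)3 and hydrolysis to (3,5-dibromo-2-methoxyphenyl)boronic acid F1, then oxidation (H2O2, NaOH, THF, 0 °C) to 3,5-dibromo-2-methoxyphenol F2. Commercial 2,4-dibromo-1-iodobenzene F3 would be converted, under the conditions of step 3, into (2,4-dibromophenyl)(2,4,6-trimethoxyphenyl)iodonium 4-methylbenzenesulfonate F4, whose transferred aryl group has no C–H between the iodonium centre and a bromine. The potassium salt of F2 and F4 (t-BuOK, THF, 40 °C) should then give the diaryl ether, and the fallback comes back to the route at 9.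

Step 3. What may go wrong: incomplete oxidation of the electron-poor, ortho-substituted iodide to trivalent iodine, or decomposition of the salt during isolation. The fallback avoids hypervalent iodine altogether: it sets out from iodide 3 and phenol 1, which would be joined by a copper-catalysed Ullmann etherification (CuI 10 mol%, picolinic acid 20 mol%, K3PO4, DMSO, 80 °C), relying on the faster reaction of C–I compared with C–Br at this temperature. It comes back to the route at 9 and makes no new compound.

Step 1. What may go wrong: slow or incomplete iodination of the doubly deactivated phenol, or halogen scrambling under acid. The fallback functionalizes C6 through nitrogen. It sets out from 1: nitration (HNO3, AcOH, 10 °C) would give 2,4-dibromo-6-nitrophenol F5, O-methylation (MeI, K2CO3, DMF) 1,5-dibromo-2-methoxy-3-nitrobenzene F6, and reduction (Fe powder, NH4Cl, EtOH/H2O, 70 °C) 3,5-dibromo-2-methoxyaniline F7. Diazotization (NaNO2, H2SO4, 0 °C) to 3,5-dibromo-2-methoxybenzenediazonium hydrogen sulfate F8 and treatment with KI (Sandmeyer-type iodination) should give the iodide, and the fallback comes back to the route at 3.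

**Further compounds**
F1 | step 4 | (3,5-dibromo-2-methoxyphenyl)boronic acid | COc1c(Br)cc(Br)cc1B(O)O
F2 | step 4 | 3,5-dibromo-2-methoxyphenol | COc1c(Br)cc(Br)cc1O
F3 | step 4 | 2,4-dibromo-1-iodobenzene | Ic1ccc(Br)cc1Br
F4 | step 4 | (2,4-dibromophenyl)(2,4,6-trimethoxyphenyl)iodonium 4-methylbenzenesulfonate | COc1cc(OC)c([I+]c2ccc(Br)cc2Br)c(OC)c1.Cc1ccc(cc1)S([O-])(=O)=O
F0 | step 3 | none | none
F5 | step 1 | 2,4-dibromo-6-nitrophenol | Oc1c(Br)cc(Br)cc1[N+](=O)[O-]
F6 | step 1 | 1,5-dibromo-2-methoxy-3-nitrobenzene | COc1c(Br)cc(Br)cc1[N+](=O)[O-]
F7 | step 1 | 3,5-dibromo-2-methoxyaniline | COc1c(Br)cc(Br)cc1N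
F8 | step 1 | 3,5-dibromo-2-methoxybenzenediazonium hydrogen sulfate | COc1c(Br)cc(Br)cc1[N+]#N.OS([O-])(=O)=O
A1 | direct plan | 2,4-dibromophenol | Oc1ccc(Br)cc1Br
A2 | direct plan | methyl bromoacetate | COC(=O)CBr
A3 | direct plan | tert-butyl 4-(2,4-dibromophenoxy)-3-oxobutanoate | CC(C)(C)OC(=O)CC(=O)COc1ccc(Br)cc1Br
A4 | direct plan | acrolein | C=CC=O
A5 | direct plan | 2-(2,4-dibromophenoxy)cyclohex-2-en-1-one | O=C1CCCC=C1Oc1ccc(Br)cc1Br
A6 | direct plan | 2-(2,4-dibromophenoxy)phenol | Oc1ccccc1Oc1ccc(Br)cc1Br
A7 | direct plan | 2,4-dibromo-6-(2,4-dibromophenoxy)phenol | Oc1c(Br)cc(Br)cc1Oc1ccc(Br)cc1Br
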